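**Not slowness.** Look for slowness first in Thursday's run, the nearest to this flask. Thursday's Sub reads 12.1 % at 1.00 min and 12.8 % at 10.0 min, so that run is flat from its first reading. Ask what stopped it.

| flask | Sub | Rea | Tsp | Ctl | remark | time |
|---|---|---|---|---|---|---|
| Wednesday's | 2.5 × 10⁻⁴ M | 0.75 mM | 0.50 mM | 25 µM | run made earlier |  |
| Friday's | 0.0010 M | 0.75 mM | 0.50 mM | 25 µM | run made earlier |  |
| Thursday's | 5.0 × 10⁻⁴ M | 0.75 mM | 1 mM | 25 µM | run made earlier |  |
| flask | 5.0 × 10⁻⁴ M | 0.750 mM | 0.500 mM | 25 µM |  | 15 min |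

- Wednesday's (time / min: Pdt / %, Rea.Pdt / %, Sub / %): 1.00: 0, 98.4, 0; 3.00: 0.2, 97.9, 0; 6.00: 0.1, 98.0, 0; 10.0: 0, 98.0, 0
- Friday's (time / min: Pdt / %, Rea.Pdt / %, Sub / %): 2.50: 23.4, 24.9, 49.0; 5.00: 23.5, 25.9, 49.8; 6.00: 24.1, 24.2, 50.1; 10.0: 24.3, 24.4, 50.7
- Thursday's (time / min: Pdt / %, Rea.Pdt / %, Sub / %): 1.00: 22.4, 61.2, 12.1; 3.00: 21.7, 62.9, 13.0; 6.00: 21.6, 61.9, 13.3; 10.0: 22.6, 62.1, 12.8

(standard deviation of a reading: 0.5 percentage points)

- why nothing more happens at 15 min, or that something still does (no working catalyst is left / forward and back rates have come level / it is still moving / all of Sub has reacted / Rea has run out first)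
- Pdt at 15 min, in percent of the Sub charged
- Rea.Pdt at 15 min, in percent of the Sub charged

- on the list of suspects stand: Tsp + Imd3 -> Tsp.Imd3; Sub + Rea.Ctl <-> Imd; Rea + Ctl -> Rea.Ctl; Imd -> Imd2; Imd3 -> Ctl + Pdt; Imd2 <-> Bpr + Imd3; Rea + Pdt -> Rea.Pdt
- the reaction counts as stopped when no species that holds the Sub changes by six tenths of a point or more over the second half of the time

**The budget.** Count one Rea for each turnover and one more for each Rea.Pdt. Then take Rea charged as a fraction of Sub charged, the Rea budget, 150 % in this flask. Thursday's readings average Sub 12.8 %, Pdt 22.1 % and Rea.Pdt 62.0 %. Sub gone plus Rea.Pdt is therefore 149 %, against a budget of 150 %.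

**The rule.** Add the Sub balance, in which Tsp.Imd3 is taken to hold the missing part. With the budget spent and no Rea held as Rea.Ctl, Pdt is 50.0 % here, minus twice the Sub left, minus the Tsp.Imd3 share.

**What matters.** An error in the Tsp.Imd3 share passes to Pdt point for point, but an error in Sub left passes doubled. Thursday's readings, flat to 10.0 min, give time no weight. So Sub left is the number to get well.

**The number.** This flask is Thursday's with half the Tsp. Thursday's gap reads 3.10 %. Assume that the gap and Sub left both scale with Tsp, a rough guess, giving 1.55 % and 6.40 %. My reckoning is then Pdt 35.6 %.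

**The result.** The forecast gives 27.5 % Pdt, 60 % Rea.Pdt and the end as Rea has run out first: “Rea is exhausted”. The flask gives Rea has run out first, with 32.7 % Pdt and 57.7 % Rea.Pdt.

    Tsp + Imd3 → Tsp.Imd3 (k = 2220 L mol⁻¹ s⁻¹)
    Sub + Rea.Ctl ⇌ Imd (K = 6210 L mol⁻¹, k = 11900 L mol⁻¹ s⁻¹)
    Rea + Ctl → Rea.Ctl (k = 1.50 × 10⁵ L mol⁻¹ s⁻¹)
    Imd → Imd2 (k = 4.40 s⁻¹)
    Imd3 → Ctl + Pdt (k = 49.0 s⁻¹)
    Imd2 ⇌ Bpr + Imd3 (K = 0.0470 M, k = 36.3 s⁻¹)
    Rea + Pdt → Rea.Pdt (k = 735 L mol⁻¹ s⁻¹)

**Second flask.** In this flask Rea stands at 0 %, the limiting reagent although charged above Sub. Sub left is 7.66 %, above my 6.40 %, and Sub gone plus Rea.Pdt makes 150 %, the budget. Now take 1.0 × 10⁻⁴ M of Ctl, the rest unchanged. Sub stands at 0 % and Rea at 0 %. Sub gone, 100 %, plus Rea.Pdt, 33.5 %, plus Rea held as Rea.Ctl, 16.5 %, makes 150 %, the same budget, and Pdt there is 64.3 %.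

The runs are calculated from invented constants, noise included.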